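**Retrosynthetic overview**
1. Cut the diaryl ether C–O bond on the ring-B side (O–C6 of the dibromophenol). It is the only strategic bond and is made last.
2. The ring A half is the O-nucleophile 2,3,4-tribromo-6-methoxyphenol, which comes from guaiacol and 3 Br2 (OH/OMe-directed SEAr).
3. The ring B half is a "2-hydroxyaryl cation" equivalent: a rhodium quinoid carbene from 2,4-dibromo-6-diazocyclohexa-2,4-dien-1-one, made by diazotising 2-amino-4,6-dibromophenol. Its C=O becomes the free OH, so no protecting group is needed.
4. No ring is formed. Both benzene rings are bought intact and all five Br are in place before the coupling.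

Assumption: the SMILES has no stereocentre and this tri-ortho-substituted diaryl ether rotates freely, so the target is achiral and there is no enantiomer to select. Carbene 6 is drawn with a bare Rh atom, with the ligand sphere of the Rh2 core omitted.

**Step 1**
Reactants: 1 guaiacol (2-methoxyphenol)
Product: 2 2,3,4-tribromo-6-methoxyphenol (4,5,6-tribromoguaiacol)
Conditions: Br2 (3.1 equiv), AcOH, 0 °C → 40 °C; pour into water, filter, recrystallise (EtOH)
Reagents that add atoms: bromine, BrBr
Why: Electrophilic aromatic bromination in which the free OH directs to its para (C4) and ortho (C6) positions and OMe directs to its para position (C5), while the remaining C3–H (meta to OH, flanked by OMe and Br) reacts last, so three equivalents stop at the 4,5,6-tribromide.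

**Step 2**
Reactants: 3 2-amino-4,6-dibromophenol
Product: 5 2,4-dibromo-6-diazocyclohexa-2,4-dien-1-one, via diazonium chloride 4 (not isolated)
Conditions: NaNO2 (1.05 equiv), 2 M aq HCl, 0–5 °C; then NaOAc to pH 5; extract CH2Cl2, dry (MgSO4), keep cold and dark
Reagents that add atoms: sodium nitrite, [Na+].[O-]N=O (outer N of the diazo group); hydrochloric acid, Cl (chloride counter-ion of 4 only)
Why: Classical diazotisation of an o-aminophenol, where the two Br make the 2-hydroxydiazonium ion strongly acidic so acetate deprotonates it to the neutral o-quinone diazide, and both Br sit meta to N2+ so no halide exchange or hydrolysis occurs.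

**Step 3**
Reactants: 2 2,3,4-tribromo-6-methoxyphenol; 5 2,4-dibromo-6-diazocyclohexa-2,4-dien-1-one
Product: 7 2,4-dibromo-6-(2,3,4-tribromo-6-methoxyphenoxy)phenol (target), via rhodium quinoid carbene 6 (not isolated)
Conditions: Rh2(esp)2 (2 mol %), 2 (1.5 equiv), 4 Å MS, DCE, 70 °C, 5 added by syringe pump over 4 h, dark
Reagents that add atoms: none
Why: Proposed new method: aromatising carbene O–H insertion used as a diaryl ether synthesis. Rh2(esp)2 expels N2 from 5 to give the strongly electrophilic quinoid carbene 6; the phenol oxygen of 2 is its only accessible nucleophilic site (both ortho positions and the para position are blocked, so C–H arylation of the phenol cannot compete) and adds to the carbene carbon; Rh departs as ring B re-aromatises to an aryloxonium phenoxide, and a proton shift to the adjacent phenoxide gives 7 with the new O on the former diazo carbon and the former C=O as the free OH, so the regiochemistry is fixed by 5; Rh(II) does not insert into C–Br, so all five Br survive; the closest known reaction type is Rh(II)-catalysed O–H insertion of α-diazocarbonyl compounds into phenols and X–H functionalisation with diazonaphthoquinones, not shown for a monocyclic polybrominated o-quinone diazide with a di-ortho-substituted, acidic phenol.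

**Compound list**
1 | guaiacol (2-methoxyphenol) | COc1ccccc1O | starting material
2 | 2,3,4-tribromo-6-methoxyphenol (4,5,6-tribromoguaiacol) | COc1cc(Br)c(Br)c(Br)c1O | intermediate
3 | 2-amino-4,6-dibromophenol | Nc1cc(Br)cc(Br)c1O | starting material
4 | 3,5-dibromo-2-hydroxybenzenediazonium chloride | Oc1c(Br)cc(Br)cc1[N+]#N.[Cl-] | intermediate
5 | 2,4-dibromo-6-diazocyclohexa-2,4-dien-1-one (o-quinone diazide) | O=C1C(Br)=CC(Br)=CC1=[N+]=[N-] | intermediate
6 | rhodium-bound 3,5-dibromo-6-oxocyclohexa-2,4-dien-1-ylidene (quinoid carbene, ligands omitted) | O=C1C(Br)=CC(Br)=CC1=[Rh] | intermediate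
7 | 2,4-dibromo-6-(2,3,4-tribromo-6-methoxyphenoxy)phenol | COc1cc(Br)c(Br)c(Br)c1Oc1cc(Br)cc(Br)c1O | target

**Step count**
Total steps: 3. Longest linear sequence: 2 (1 → 2 → 7, or 3 → 5 → 7). The route uses no protecting groups and no halogenation after the coupling.

**Steps most likely to fail**

*Step 3 (proposed new step).*
- Risks: N2 loss from the electron-poor diazide may be slow. Wolff ring contraction may compete. The carbene may insert into adventitious water or into the OH of product 7.
- Fallback (known chemistry), from 2 back to 7: heat 2 with 2-fluorobenzaldehyde and K2CO3 in DMAc (SNAr) to give 2-(2,3,4-tribromo-6-methoxyphenoxy)benzaldehyde F1. Baeyer–Villiger oxidation with mCPBA in CH2Cl2 gives 2-(2,3,4-tribromo-6-methoxyphenoxy)phenyl formate F2. Aqueous NaOH/MeOH, then acid, cleaves it to 2-(2,3,4-tribromo-6-methoxyphenoxy)phenol F3. Br2 (2 equiv) in AcOH then brominates only para and ortho to the free OH of ring B, because ring A is deactivated by three Br, and this delivers 7.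

*Step 1.*
- Risks: the third bromine may enter partly at C3 instead of C5, giving the 3,4,6-isomer. Over-bromination to tetrabromoguaiacol is also possible.
- Fallback, from 1 back to 2, reverses the directing hierarchy so that C5 is set first. Acetylate 1 (Ac2O, pyridine) to 2-methoxyphenyl acetate F4. With the OH masked, NBS in MeCN brominates para to OMe to give 5-bromo-2-methoxyphenyl acetate F5. Aqueous NaOH/MeOH, then acid, gives 5-bromo-2-methoxyphenol F6. Br2 (2 equiv) in AcOH then fills the para and ortho positions of the free OH and gives 2 unambiguously.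

*Step 2.*
- Risks: the neutral diazide 5 is light- and heat-sensitive and energetic. It must also reach step 3 dry.
- Fallback, from 3 back to 7, avoids isolating any diazo compound and uses a C–I electrophile instead. Diazotise 3 as above and treat the cold solution of 4 directly with KI to give 2,4-dibromo-6-iodophenol F7. MOMCl and iPr2NEt in CH2Cl2 give 1,5-dibromo-3-iodo-2-(methoxymethoxy)benzene F8. Ullmann ether coupling with 2 (CuI, picolinic acid, Cs2CO3, dioxane, 90 °C), selective for C–I over C–Br, gives 1,2,3-tribromo-4-[3,5-dibromo-2-(methoxymethoxy)phenoxy]-5-methoxybenzene F9. HCl in MeOH removes the MOM group and leaves the aryl methyl ether intact, giving 7.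

**Further compounds**
F1 | step 3 | 2-(2,3,4-tribromo-6-methoxyphenoxy)benzaldehyde | COc1cc(Br)c(Br)c(Br)c1Oc1ccccc1C=O
F2 | step 3 | 2-(2,3,4-tribromo-6-methoxyphenoxy)phenyl formate | COc1cc(Br)c(Br)c(Br)c1Oc1ccccc1OC=O
F3 | step 3 | 2-(2,3,4-tribromo-6-methoxyphenoxy)phenol | COc1cc(Br)c(Br)c(Br)c1Oc1ccccc1O
F4 | step 1 | 2-methoxyphenyl acetate | COc1ccccc1OC(C)=O
F5 | step 1 | 5-bromo-2-methoxyphenyl acetate | COc1ccc(Br)cc1OC(C)=O
F6 | step 1 | 5-bromo-2-methoxyphenol | COc1ccc(Br)cc1O
F7 | step 2 | 2,4-dibromo-6-iodophenol | Oc1c(Br)cc(Br)cc1I
F8 | step 2 | 1,5-dibromo-3-iodo-2-(methoxymethoxy)benzene | COCOc1c(Br)cc(Br)cc1I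
F9 | step 2 | 1,2,3-tribromo-4-[3,5-dibromo-2-(methoxymethoxy)phenoxy]-5-methoxybenzene | COCOc1c(Br)cc(Br)cc1Oc1c(OC)cc(Br)c(Br)c1Br
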